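**Retrosynthetic overview**

1. The last step removes a MOM group from the 7‑oxygen. Before that, the pyran‑2‑one ring of the coumarin is opened into three components: aryl iodide 7 (supplies chroman C6), ethoxyacetylene 11 (supplies lactone C2 and C3) and salicylaldehyde 10 (supplies C4, the benzo ring and O1).
2. In the forward direction one flask forms the C6(chroman)–C3(coumarin) bond by Sonogashira coupling, then O1–C2 by phenol capture of the arylketene released from the ynol ether, then C3=C4 by aldol condensation onto the ortho‑formyl group.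
3. Enabling feature: C3 of the pyranone ring is both the α‑carbon of the lactone carbonyl C2 and the carbon bearing the chroman ring, and C4 is a CH on an arene with an ortho oxygen (O1). The ring is therefore an arylketene (C2=C3) plus salicylaldehyde retron.
4. Iodide 7: the chroman pyran ring is made first by chromenylation of 2,4‑dihydroxybenzaldehyde with prenal, which fixes the 5‑O/6‑C pattern. Hydrogenation, O‑methylation and CHO → CO2H → I (ipso‑iododecarboxylation) then place iodine exactly at C6.
5. Aldehyde 10: formylation of 5‑methoxyresorcinol, then MOM protection of the non‑chelated OH. Ring order: chroman pyran ring (step 1), then coumarin pyranone ring (step 8); both benzene rings are bought.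

Key step: step 8

Remark: the target has no stereocentre, so no stereocontrol is needed anywhere in the route.

**Route**

Step 1
Reactants: 1 2,4‑dihydroxybenzaldehyde; 2 3‑methylbut‑2‑enal (prenal)
Product: 3 5‑hydroxy‑2,2‑dimethyl‑2H‑chromene‑6‑carbaldehyde
Conditions: pyridine, 140 °C, sealed tube
Reagents that add atoms: none
Why: Pyridine‑mediated chromenylation (Knoevenagel‑type condensation at the ring carbon between the two hydroxyls, then oxa‑6π electrocyclisation through the free 4‑OH) should give the angular 5‑hydroxy‑6‑formyl chromene, because the chelated 2‑OH/CHO pair fixes the bond alternation in favour of attack at that carbon.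

Step 2
Reactants: 3 5‑hydroxy‑2,2‑dimethyl‑2H‑chromene‑6‑carbaldehyde
Product: 4 5‑hydroxy‑2,2‑dimethylchroman‑6‑carbaldehyde
Conditions: H2 (1 atm), 10% Pd/C, EtOAc, rt, stopped after 1 equiv H2
Reagents that add atoms: none
Why: Heterogeneous catalytic hydrogenation should saturate the styrene‑type C3=C4 bond much faster than it reduces the hydrogen‑bonded, electron‑rich aryl aldehyde.

Step 3
Reactants: 4 5‑hydroxy‑2,2‑dimethylchroman‑6‑carbaldehyde
Product: 5 5‑methoxy‑2,2‑dimethylchroman‑6‑carbaldehyde
Conditions: MeI, K2CO3, DMF, 50 °C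
Reagents that add atoms: iodomethane, CI
Why: Williamson O‑methylation of the only acidic site, the chelated 5‑OH, is reliable in a dipolar aprotic solvent.

Step 4
Reactants: 5 5‑methoxy‑2,2‑dimethylchroman‑6‑carbaldehyde
Product: 6 5‑methoxy‑2,2‑dimethylchroman‑6‑carboxylic acid
Conditions: NaClO2, NaH2PO4, 2‑methyl‑2‑butene, t‑BuOH/H2O, rt
Reagents that add atoms: sodium chlorite, [Na+].[O-]Cl=O
Why: Pinnick oxidation takes the aldehyde to the acid under buffered conditions, while 2‑methyl‑2‑butene scavenges HOCl and so protects the electron‑rich ring from chlorination.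

Step 5
Reactants: 6 5‑methoxy‑2,2‑dimethylchroman‑6‑carboxylic acid
Product: 7 6‑iodo‑5‑methoxy‑2,2‑dimethylchroman
Conditions: I2 (3 equiv), K3PO4, MeCN, 100 °C, sealed tube
Reagents that add atoms: iodine, II
Why: Transition‑metal‑free ipso‑iododecarboxylation of ortho‑alkoxybenzoic acids should replace CO2H by iodine exactly at C6, transferring the regiochemistry set in step 1 to the halide.

Step 6
Reactants: 8 5‑methoxyresorcinol
Product: 9 2,4‑dihydroxy‑6‑methoxybenzaldehyde
Conditions: POCl3, DMF, MeCN, 0 °C to rt; then H2O, 50 °C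
Reagents that add atoms: N,N‑dimethylformamide, CN(C)C=O; water, O
Why: Vilsmeier–Haack formylation of this phloroglucinol‑type ring should occur para to a free hydroxyl, at either of the two equivalent carbons between OH and OMe, in preference to the carbon between the two hydroxyls.

Step 7
Reactants: 9 2,4‑dihydroxy‑6‑methoxybenzaldehyde
Product: 10 2‑hydroxy‑6‑methoxy‑4‑(methoxymethoxy)benzaldehyde
Conditions: MOMCl (1.05 equiv), i‑Pr2NEt, CH2Cl2, 0 °C
Reagents that add atoms: chloromethyl methyl ether, COCCl
Why: The 4‑OH (para to CHO, not hydrogen‑bonded) is the more acidic and nucleophilic phenol and should be etherified selectively, the 2‑OH staying locked in its chelate with the formyl group.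

Step 8
Reactants: 7 6‑iodo‑5‑methoxy‑2,2‑dimethylchroman; 10 2‑hydroxy‑6‑methoxy‑4‑(methoxymethoxy)benzaldehyde; 11 ethoxyacetylene
Product: 15 5‑methoxy‑3‑(5‑methoxy‑2,2‑dimethylchroman‑6‑yl)‑7‑(methoxymethoxy)‑2H‑chromen‑2‑one, via aryl ynol ether 12 (not isolated), via arylketene 13 (not isolated), via aryl ester 14 (not isolated)
Conditions: 7, 11 (1.5 equiv), PdCl2(PPh3)2 (3 mol%), CuI (5 mol%), Et3N, toluene, rt; N2 sparge to remove excess 11; add 10, 125 °C (sealed); then DBU (0.2 equiv), 125 °C; one flask
Reagents that add atoms: none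
Why: Proposed new method: Sonogashira coupling of iodide 7 with ethoxyacetylene forms the C6(chroman)–C3 bond and gives ynol ether 12, which on heating loses ethylene by a retro‑ene reaction to arylketene 13; the single free phenol of 10 (O1) adds to the ketene to give ester 14 as its enolate, which closes the pyran‑2‑one ring by aldol addition of C3 to the ortho‑formyl carbon (C4) and E1cB loss of water. The closest known reaction types are the Sonogashira coupling of 1‑alkoxyalkynes with aryl iodides, the thermal retro‑ene generation of ketenes from alkynyl ethers with capture by O–H nucleophiles, and the Perkin–Oglialoro cyclisation of O‑arylacetyl salicylaldehydes to 3‑arylcoumarins; their union in one flask as a three‑component coumarin synthesis is the part without precedent. The only ring closed is the six‑membered lactone ring, by a 6‑(enolendo)‑exo‑trig aldol closure made irreversible by dehydration to the conjugated pyranone. No stereocentre survives, since the transient C4 carbinol is eliminated. The step needs chemoselective capture of the ketene by O1, which is secured by the MOM group on the 7‑oxygen and by removing excess 11 before heating so that no parent ketene competes; the position of attachment on the chroman is fixed by the iodine.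

Step 9
Reactants: 15 5‑methoxy‑3‑(5‑methoxy‑2,2‑dimethylchroman‑6‑yl)‑7‑(methoxymethoxy)‑2H‑chromen‑2‑one
Product: 16 7‑hydroxy‑5‑methoxy‑3‑(5‑methoxy‑2,2‑dimethylchroman‑6‑yl)‑2H‑chromen‑2‑one (target)
Conditions: 3 M aq. HCl, MeOH/THF, 50 °C
Reagents that add atoms: none
Why: Acid‑catalysed acetal cleavage removes the MOM group, while the aryl methyl ethers, the lactone and the tertiary alkyl aryl ether of the chroman should be stable to dilute HCl in methanol.

**Compound list**

1 | 2,4‑dihydroxybenzaldehyde | O=Cc1ccc(O)cc1O | starting material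
2 | 3‑methylbut‑2‑enal (prenal) | CC(C)=CC=O | starting material
3 | 5‑hydroxy‑2,2‑dimethyl‑2H‑chromene‑6‑carbaldehyde | CC1(C)C=Cc2c(O)c(C=O)ccc2O1 | intermediate
4 | 5‑hydroxy‑2,2‑dimethylchroman‑6‑carbaldehyde | CC1(C)CCc2c(O)c(C=O)ccc2O1 | intermediate
5 | 5‑methoxy‑2,2‑dimethylchroman‑6‑carbaldehyde | COc1c(C=O)ccc2OC(C)(C)CCc12 | intermediate
6 | 5‑methoxy‑2,2‑dimethylchroman‑6‑carboxylic acid | COc1c(C(=O)O)ccc2OC(C)(C)CCc12 | intermediate
7 | 6‑iodo‑5‑methoxy‑2,2‑dimethylchroman | COc1c(I)ccc2OC(C)(C)CCc12 | intermediate
8 | 5‑methoxyresorcinol | COc1cc(O)cc(O)c1 | starting material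
9 | 2,4‑dihydroxy‑6‑methoxybenzaldehyde | COc1cc(O)cc(O)c1C=O | intermediate
10 | 2‑hydroxy‑6‑methoxy‑4‑(methoxymethoxy)benzaldehyde | COCOc1cc(O)c(C=O)c(OC)c1 | intermediate
11 | ethoxyacetylene | CCOC#C | starting material
12 | 6‑(ethoxyethynyl)‑5‑methoxy‑2,2‑dimethylchroman | CCOC#Cc1ccc2OC(C)(C)CCc2c1OC | intermediate
13 | (5‑methoxy‑2,2‑dimethylchroman‑6‑yl)ketene | O=C=Cc1ccc2OC(C)(C)CCc2c1OC | intermediate
14 | 2‑formyl‑3‑methoxy‑5‑(methoxymethoxy)phenyl 2‑(5‑methoxy‑2,2‑dimethylchroman‑6‑yl)acetate | COCOc1cc(OC)c(C=O)c(OC(=O)Cc2ccc3OC(C)(C)CCc3c2OC)c1 | intermediate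
15 | 5‑methoxy‑3‑(5‑methoxy‑2,2‑dimethylchroman‑6‑yl)‑7‑(methoxymethoxy)‑2H‑chromen‑2‑one | COCOc1cc(OC)c2cc(-c3ccc4OC(C)(C)CCc4c3OC)c(=O)oc2c1 | intermediate
16 | 7‑hydroxy‑5‑methoxy‑3‑(5‑methoxy‑2,2‑dimethylchroman‑6‑yl)‑2H‑chromen‑2‑one | COc1c(-c2cc3c(OC)cc(O)cc3oc2=O)ccc2c1CCC(C)(C)O2 | target

**Step count**

Total steps: 9. Longest linear sequence: 7 (steps 1–5, 8, 9).

**Steps most likely to fail**

Step 8 (proposed new method). The ynol ether may hydrate or oligomerise on the residual Pd/Cu salts at 125 °C, the ketene may dimerise instead of being captured by the hindered, chelated phenol, or the aldol closure onto the electron‑rich, doubly ortho‑substituted aldehyde may stall. The fallback uses known chemistry and sets out from 7. Palladium‑catalysed coupling of 7 with the Reformatsky reagent of tert‑butyl bromoacetate (BrZnCH2CO2t‑Bu, Pd2(dba)3/XPhos, THF, 60 °C) should give tert‑butyl 2‑(5‑methoxy‑2,2‑dimethylchroman‑6‑yl)acetate F1. Cleavage with TFA in CH2Cl2 should give 2‑(5‑methoxy‑2,2‑dimethylchroman‑6‑yl)acetic acid F2. Steglich esterification of F2 with 10 (DCC, DMAP, CH2Cl2) then gives ester 14, this time isolated, and DBU‑mediated Perkin–Oglialoro‑type ring closure rejoins the route at 15.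

Step 5. Electrophilic iodination of the activated C8 position may compete with ipso substitution, or protodecarboxylation may remove the handle without installing iodine. The fallback sets out from 5. Dakin oxidation (mCPBA, CH2Cl2) should give 5‑methoxy‑2,2‑dimethylchroman‑6‑yl formate F3, and methanolysis (K2CO3, MeOH) the phenol 5‑methoxy‑2,2‑dimethylchroman‑6‑ol F4. Triflation (Tf2O, pyridine, CH2Cl2, 0 °C) gives 5‑methoxy‑2,2‑dimethylchroman‑6‑yl trifluoromethanesulfonate F5. F5 takes the place of 7 in step 8 (Pd(PPh3)4, CuI, Et3N, DMF, 65 °C sealed for the coupling, then as before), passing through 12, 13 and 14 and rejoining the route at 15.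

Step 1. Annulation at the other free ring carbon (linear chromene) and self‑condensation of prenal at 140 °C may lower conversion and complicate purification. The fallback sets out from 1. Selective O‑alkylation of the non‑chelated 4‑OH with 3‑chloro‑3‑methylbut‑1‑yne (K2CO3, KI, CuI cat., acetone, 60 °C) should give 2‑hydroxy‑4‑((2‑methylbut‑3‑yn‑2‑yl)oxy)benzaldehyde F6. Thermolysis of F6 (N,N‑diethylaniline, 190 °C) should proceed by aryl propargyl Claisen rearrangement to the carbon between the two oxygens, 1,5‑hydrogen shift and oxa‑6π electrocyclisation, rejoining the route at 3.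

**Further compounds**

F1 | step 8 | tert‑butyl 2‑(5‑methoxy‑2,2‑dimethylchroman‑6‑yl)acetate | COc1c(CC(=O)OC(C)(C)C)ccc2OC(C)(C)CCc12
F2 | step 8 | 2‑(5‑methoxy‑2,2‑dimethylchroman‑6‑yl)acetic acid | COc1c(CC(=O)O)ccc2OC(C)(C)CCc12
F3 | step 5 | 5‑methoxy‑2,2‑dimethylchroman‑6‑yl formate | COc1c(OC=O)ccc2OC(C)(C)CCc12
F4 | step 5 | 5‑methoxy‑2,2‑dimethylchroman‑6‑ol | COc1c(O)ccc2OC(C)(C)CCc12
F5 | step 5 | 5‑methoxy‑2,2‑dimethylchroman‑6‑yl trifluoromethanesulfonate | COc1c(OS(=O)(=O)C(F)(F)F)ccc2OC(C)(C)CCc12
F6 | step 1 | 2‑hydroxy‑4‑((2‑methylbut‑3‑yn‑2‑yl)oxy)benzaldehyde | C#CC(C)(C)Oc1ccc(C=O)c(O)c1
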